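**Retrosynthetic overview**
1. The (3Z)-trisubstituted olefin is cut by a silicon-tethered ring-closing metathesis: the two hydroxyl groups are tied in an eight-membered silaketal, which splits the target into a decalin-bearing 2-substituted allyl alcohol and a hydroxybutenyl lactone.
2. Lactone half: chiral phosphoric acid allylboration of a formyl butyrolactone, which comes from enamine-catalysed α-hydroxymethylation of methyl 4-oxobutanoate (the lactone ring closes here).
3. Decalin half: methallyl-dianion alkylation of an allylic bromide, from the enoate, from enol triflate/methyl coupling of a cis-fused bicyclic β-keto ester.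
4. Key step: chiral Brønsted acid proton-initiated bicyclization of a (Z)-polyene β-keto ester made from nerylacetone; the (Z)-olefin encodes the cis ring fusion.
5. Ring order: rings A and B together (step 2), lactone ring (step 8), temporary eight-membered silaketal (step 11, opened in the same flask).

Assumption: the target is taken exactly as drawn, i.e. the cis-fused (4aR,8aS)-decalin with (1R)-carbinol, (4S)-lactone and (3Z)-olefin; the catalyst antipodes named are those expected by analogy to give the drawn enantiomers, and the mirror-image catalyst is used if the sense proves opposite.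

Step 1
Reactants: 1 nerylacetone, (5Z)-6,10-dimethylundeca-5,9-dien-2-one
Product: 3 methyl (6Z)-7,11-dimethyl-3-oxododeca-6,10-dienoate, via sodium enolate 2 (not isolated)
Conditions: NaH (2.5 equiv), (MeO)2CO, THF, reflux; then aq. HCl
Reagents that add atoms: dimethyl carbonate, COC(=O)OC
Why: Claisen-type C-carbomethoxylation of the methyl ketone occurs at the less hindered methyl group and is driven by irreversible deprotonation of the β-keto ester, while the (Z)-olefin that later encodes the cis ring fusion is untouched.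

Step 2
Reactants: 3 methyl (6Z)-7,11-dimethyl-3-oxododeca-6,10-dienoate
Product: 4 methyl (1S,4aR,8aS)-5,5,8a-trimethyl-2-oxodecahydronaphthalene-1-carboxylate
Conditions: (S,S)-IDPi acid HN[P(=NSO2CF3)(O,O'-BINOL*)]2, BINOL* = (S)-3,3'-bis[3,5-bis(trifluoromethyl)phenyl]-1,1'-bi-2-naphthol (5 mol%), (CF3)3COH, −20 °C
Reagents that add atoms: none
Why: Proposed new method: the confined chiral acid protonates C10 of the terminal olefin of the folded polyene inside its pocket, and the C11 cation is trapped by the (6Z)-olefin and then by the hydrogen-bonded enol carbon C2 in one antiperiplanar Stork–Eschenmoser cascade (ring A chair, ring B boat-like), so the (Z)-geometry becomes the cis ring fusion, the fold selected by the chiral ion pair sets C4a and C8a as (4aR,8aS), and the enol proton returns to the IDPi anion for turnover (C1 is epimerizable, drawn as the expected equatorial ester, and is erased in step 3); the closest known reaction types are the IDPi-catalysed proton-initiated cyclization of hydroxyl-terminated homofarnesol-type polyenes (trans-fused) and the racemic SnCl4-mediated cyclization of polyene β-keto esters.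

Step 3
Reactants: 4 methyl (1S,4aR,8aS)-5,5,8a-trimethyl-2-oxodecahydronaphthalene-1-carboxylate
Product: 6 methyl (4aR,8aS)-5,5,8a-trimethyl-2-{[(trifluoromethyl)sulfonyl]oxy}-3,4,4a,5,6,7,8,8a-octahydronaphthalene-1-carboxylate, via sodium enolate 5 (not isolated)
Conditions: NaH, Et2O, 0 °C; then Tf2O, −78 to 0 °C
Reagents that add atoms: trifluoromethanesulfonic anhydride, O=S(=O)(OS(=O)(=O)C(F)(F)F)C(F)(F)F
Why: O-sulfonylation of the stabilized β-keto ester enolate (enol triflate formation) is regiodefined because only C1 lies between the two carbonyl groups, and it removes the labile C1 center while C4a and C8a are untouched.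

Step 4
Reactants: 6 methyl (4aR,8aS)-5,5,8a-trimethyl-2-{[(trifluoromethyl)sulfonyl]oxy}-3,4,4a,5,6,7,8,8a-octahydronaphthalene-1-carboxylate
Product: 7 methyl (4aR,8aS)-2,5,5,8a-tetramethyl-3,4,4a,5,6,7,8,8a-octahydronaphthalene-1-carboxylate
Conditions: MeMgBr (1.5 equiv), Fe(acac)3 (5 mol%), THF/NMP, −30 °C
Reagents that add atoms: methylmagnesium bromide, C[Mg]Br
Why: iron-catalysed Kumada-type cross-coupling of an electron-poor enol triflate with a methyl Grignard reagent is fast at −30 °C, tolerates the ester and fixes the tetrasubstituted ring B olefin exactly where the triflate was.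

Step 5
Reactants: 7 methyl (4aR,8aS)-2,5,5,8a-tetramethyl-3,4,4a,5,6,7,8,8a-octahydronaphthalene-1-carboxylate
Product: 9 [(4aR,8aS)-2,5,5,8a-tetramethyl-3,4,4a,5,6,7,8,8a-octahydronaphthalen-1-yl]methanol, via aluminium alkoxide 8 (not isolated)
Conditions: iBu2AlH (3 equiv), CH2Cl2, −78 to 0 °C; then aq. potassium sodium tartrate
Reagents that add atoms: none
Why: 1,2-reduction of the twisted, poorly conjugated enoate by diisobutylaluminium hydride gives the primary allylic alcohol without touching the tetrasubstituted olefin or the ring-fusion centers.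

Step 6
Reactants: 9 [(4aR,8aS)-2,5,5,8a-tetramethyl-3,4,4a,5,6,7,8,8a-octahydronaphthalen-1-yl]methanol
Product: 10 [(4aR,8aS)-2,5,5,8a-tetramethyl-3,4,4a,5,6,7,8,8a-octahydronaphthalen-1-yl]methyl bromide
Conditions: CBr4, PPh3, CH2Cl2, 0 °C
Reagents that add atoms: carbon tetrabromide, BrC(Br)(Br)Br
Why: the Appel reaction converts the primary allylic alcohol into the bromide under neutral conditions that do not ionize the allyl system, so no allylic transposition or olefin migration is expected.

Step 7
Reactants: 10 [(4aR,8aS)-2,5,5,8a-tetramethyl-3,4,4a,5,6,7,8,8a-octahydronaphthalen-1-yl]methyl bromide; 11 2-methylprop-2-en-1-ol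
Product: 14 2-methylidene-4-[(4aR,8aS)-2,5,5,8a-tetramethyl-3,4,4a,5,6,7,8,8a-octahydronaphthalen-1-yl]butan-1-ol, via dilithiated methallyl alcohol 12 (not isolated), via lithium alkoxide 13 (not isolated)
Conditions: 11 (3 equiv), n-BuLi (6 equiv), TMEDA, Et2O/hexane, 0 °C to rt; then 10, THF, −78 °C to rt; then H2O
Reagents that add atoms: none
Why: the C,O-dianion of methallyl alcohol is a 2-(hydroxymethyl)allyl anion equivalent whose carbanion displaces the primary allylic bromide by SN2 substitution, installing the two-carbon link and the 1,1-disubstituted olefin needed for metathesis in one operation.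

Step 8
Reactants: 15 methyl 4-oxobutanoate
Product: 17 (3S)-5-oxooxolane-3-carbaldehyde, via hydroxy aldehyde 16 (not isolated)
Conditions: aq. HCHO (37%, 3 equiv), (R)-2-[diphenyl(trimethylsilyloxy)methyl]pyrrolidine (10 mol%), toluene, pH 7 buffer (NaH2PO4/Na2HPO4), rt; then p-TsOH (cat.), MgSO4, CH2Cl2, rt
Reagents that add atoms: formaldehyde, C=O
Why: enamine-catalysed α-hydroxymethylation (cross-aldol with formaldehyde) sets the first stereocenter of this fragment, formaldehyde adding to the enamine face left open by the diaryl(silyloxy)methyl group to give the (S)-aldehyde, and the primary alcohol then closes onto the ester so that the lactone is formed before any competing secondary hydroxyl exists.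

Step 9
Reactants: 17 (3S)-5-oxooxolane-3-carbaldehyde
Product: 19 (4S)-4-[(1R)-1-hydroxybut-3-en-1-yl]oxolan-2-one, via pinacol borate ester 18 (not isolated)
Conditions: allylB(pin) (1.2 equiv), (R)-TRIP [(R)-3,3'-bis(2,4,6-triisopropylphenyl)-1,1'-binaphthyl-2,2'-diyl hydrogen phosphate] (5 mol%), toluene, −30 °C; then aq. NaHCO3
Reagents that add atoms: allylboronic acid pinacol ester, C=CCB1OC(C)(C)C(C)(C)O1
Why: chiral phosphoric acid-catalysed allylboration proceeds through a chair-like six-membered transition state in which the acid binds the boronate oxygen and directs the allyl group to the Re face of the aldehyde, setting the (1R)-carbinol under catalyst control because the adjacent center carries two nearly equal ring arms and exerts little bias.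

Step 10
Reactants: 19 (4S)-4-[(1R)-1-hydroxybut-3-en-1-yl]oxolan-2-one; 14 2-methylidene-4-[(4aR,8aS)-2,5,5,8a-tetramethyl-3,4,4a,5,6,7,8,8a-octahydronaphthalen-1-yl]butan-1-ol
Product: 21 (4S)-4-[(1R)-1-({[(2-methylidene-4-{(4aR,8aS)-2,5,5,8a-tetramethyl-3,4,4a,5,6,7,8,8a-octahydronaphthalen-1-yl}butyl)oxy]di(propan-2-yl)silyl}oxy)but-3-en-1-yl]oxolan-2-one, via chlorosilane 20 (not isolated)
Conditions: 19, iPr2SiCl2 (1.2 equiv), imidazole (3 equiv), CH2Cl2, 0 °C; then 14 (1.0 equiv), rt
Reagents that add atoms: dichlorodi(propan-2-yl)silane, CC(C)[Si](Cl)(Cl)C(C)C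
Why: stepwise nucleophilic substitution at silicon stops cleanly at the monochlorosilane with the hindered secondary alcohol and is completed by the primary allylic alcohol, giving the unsymmetrical silaketal that is both the only protecting group of the route and the tether for ring closure, with no stereocenter touched.

Step 11
Reactants: 21 (4S)-4-[(1R)-1-({[(2-methylidene-4-{(4aR,8aS)-2,5,5,8a-tetramethyl-3,4,4a,5,6,7,8,8a-octahydronaphthalen-1-yl}butyl)oxy]di(propan-2-yl)silyl}oxy)but-3-en-1-yl]oxolan-2-one
Product: 23 (4S)-4-[(1R,3Z)-1-hydroxy-4-(hydroxymethyl)-6-[(4aR,8aS)-2,5,5,8a-tetramethyl-3,4,4a,5,6,7,8,8a-octahydronaphthalen-1-yl]hex-3-en-1-yl]oxolan-2-one, via cyclic silaketal 22 (not isolated)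
Conditions: second-generation Grubbs catalyst RuCl2(=CHPh)(H2IMes)(PCy3) (10 mol%), toluene (2 mM), 80 °C; then HF·pyridine, THF, 0 °C to rt
Reagents that add atoms: none
Why: silicon-tethered ring-closing metathesis joins the terminal and the 1,1-disubstituted olefin (the tetrasubstituted ring B olefin is inert), and the eight-membered ring can only hold a cis ring olefin, which places the oxygenated methylene and C2 of the hexenyl chain on the same side, i.e. the required (3Z)-geometry; HF·pyridine then excises silicon under non-basic conditions that should not translactonize the hydroxy lactone.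

**Compound list**
1 | nerylacetone, (5Z)-6,10-dimethylundeca-5,9-dien-2-one | CC(=O)CC/C=C(/C)CCC=C(C)C | starting material
2 | sodium enolate of 3 (sodium salt, C2 carbanion form drawn) | [Na+].COC(=O)[CH-]C(=O)CC/C=C(/C)CCC=C(C)C | intermediate
3 | methyl (6Z)-7,11-dimethyl-3-oxododeca-6,10-dienoate | COC(=O)CC(=O)CC/C=C(/C)CCC=C(C)C | intermediate
4 | methyl (1S,4aR,8aS)-5,5,8a-trimethyl-2-oxodecahydronaphthalene-1-carboxylate (cis-fused; C1 epimerizable) | O=C1[C@@H](C(=O)OC)[C@@]2(C)CCCC(C)(C)[C@H]2CC1 | intermediate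
5 | sodium (4aR,8aS)-1-(methoxycarbonyl)-5,5,8a-trimethyl-3,4,4a,5,6,7,8,8a-octahydronaphthalen-2-olate | [Na+].[O-]C1=C(C(=O)OC)[C@@]2(C)CCCC(C)(C)[C@H]2CC1 | intermediate
6 | methyl (4aR,8aS)-5,5,8a-trimethyl-2-{[(trifluoromethyl)sulfonyl]oxy}-3,4,4a,5,6,7,8,8a-octahydronaphthalene-1-carboxylate | O=S(=O)(OC1=C(C(=O)OC)[C@@]2(C)CCCC(C)(C)[C@H]2CC1)C(F)(F)F | intermediate
7 | methyl (4aR,8aS)-2,5,5,8a-tetramethyl-3,4,4a,5,6,7,8,8a-octahydronaphthalene-1-carboxylate | CC1=C(C(=O)OC)[C@@]2(C)CCCC(C)(C)[C@H]2CC1 | intermediate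
8 | bis(2-methylpropyl){[(4aR,8aS)-2,5,5,8a-tetramethyl-3,4,4a,5,6,7,8,8a-octahydronaphthalen-1-yl]methoxy}alumane | CC1=C(CO[Al](CC(C)C)CC(C)C)[C@@]2(C)CCCC(C)(C)[C@H]2CC1 | intermediate
9 | [(4aR,8aS)-2,5,5,8a-tetramethyl-3,4,4a,5,6,7,8,8a-octahydronaphthalen-1-yl]methanol | CC1=C(CO)[C@@]2(C)CCCC(C)(C)[C@H]2CC1 | intermediate
10 | [(4aR,8aS)-2,5,5,8a-tetramethyl-3,4,4a,5,6,7,8,8a-octahydronaphthalen-1-yl]methyl bromide | CC1=C(CBr)[C@@]2(C)CCCC(C)(C)[C@H]2CC1 | intermediate
11 | 2-methylprop-2-en-1-ol (methallyl alcohol) | C=C(C)CO | starting material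
12 | dilithiated methallyl alcohol, lithium 2-(lithiomethyl)prop-2-en-1-olate | [Li]CC(=C)CO[Li] | intermediate
13 | lithium alkoxide of 14 | CC1=C(CCC(=C)CO[Li])[C@@]2(C)CCCC(C)(C)[C@H]2CC1 | intermediate
14 | 2-methylidene-4-[(4aR,8aS)-2,5,5,8a-tetramethyl-3,4,4a,5,6,7,8,8a-octahydronaphthalen-1-yl]butan-1-ol | CC1=C(CCC(=C)CO)[C@@]2(C)CCCC(C)(C)[C@H]2CC1 | intermediate
15 | methyl 4-oxobutanoate | COC(=O)CCC=O | starting material
16 | methyl (3S)-3-formyl-4-hydroxybutanoate | COC(=O)C[C@H](C=O)CO | intermediate
17 | (3S)-5-oxooxolane-3-carbaldehyde | O=C[C@@H]1COC(=O)C1 | intermediate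
18 | (4S)-4-{(1R)-1-[(4,4,5,5-tetramethyl-1,3,2-dioxaborolan-2-yl)oxy]but-3-en-1-yl}oxolan-2-one | C=CC[C@@H](OB1OC(C)(C)C(C)(C)O1)[C@@H]1COC(=O)C1 | intermediate
19 | (4S)-4-[(1R)-1-hydroxybut-3-en-1-yl]oxolan-2-one | C=CC[C@@H](O)[C@@H]1COC(=O)C1 | intermediate
20 | (4S)-4-[(1R)-1-{[chlorodi(propan-2-yl)silyl]oxy}but-3-en-1-yl]oxolan-2-one | C=CC[C@@H](O[Si](Cl)(C(C)C)C(C)C)[C@@H]1COC(=O)C1 | intermediate
21 | (4S)-4-[(1R)-1-({[(2-methylidene-4-{(4aR,8aS)-2,5,5,8a-tetramethyl-3,4,4a,5,6,7,8,8a-octahydronaphthalen-1-yl}butyl)oxy]di(propan-2-yl)silyl}oxy)but-3-en-1-yl]oxolan-2-one | CC1=C(CCC(=C)CO[Si](C(C)C)(C(C)C)O[C@H](CC=C)[C@@H]3COC(=O)C3)[C@@]2(C)CCCC(C)(C)[C@H]2CC1 | intermediate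
22 | (5Z,8R)-8-[(3S)-5-oxooxolan-3-yl]-2,2-di(propan-2-yl)-5-{2-[(4aR,8aS)-2,5,5,8a-tetramethyl-3,4,4a,5,6,7,8,8a-octahydronaphthalen-1-yl]ethyl}-7,8-dihydro-4H-1,3,2-dioxasilocine | CC1=C(CC/C3=C/C[C@H]([C@@H]4COC(=O)C4)O[Si](C(C)C)(C(C)C)OC3)[C@@]2(C)CCCC(C)(C)[C@H]2CC1 | intermediate
23 | (4S)-4-[(1R,3Z)-1-hydroxy-4-(hydroxymethyl)-6-[(4aR,8aS)-2,5,5,8a-tetramethyl-3,4,4a,5,6,7,8,8a-octahydronaphthalen-1-yl]hex-3-en-1-yl]oxolan-2-one | CC1=C(CC/C(=C/C[C@@H](O)[C@@H]2COC(=O)C2)CO)[C@@]2(C)CCCC(C)(C)[C@H]2CC1 | target

**Step count and risks**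
Total: 11 steps. Longest linear sequence: 9 steps (steps 1–7, 10, 11).

The three steps most likely to fail:

Step 2 (the proposed new cyclization). The risks are termination at the enol oxygen instead of carbon, loss of the cis ring fusion through a stepwise pathway, and low enantioselectivity. The fallback sets out from 3 and comes back at 4. Compound 3 is treated with SnCl4 (2 equiv) in CH2Cl2 at 0 °C, the established Lewis-acid cyclization of polyene β-keto esters, in which the (Z)-olefin is expected to give the cis-fused keto ester as the racemate. This is 4 together with its mirror image, methyl (1R,4aS,8aR)-5,5,8a-trimethyl-2-oxodecahydronaphthalene-1-carboxylate F1. The two are separated by preparative supercritical-fluid chromatography on a chiral stationary phase, and 4 re-enters at step 3. This gives up catalyst control of the first stereocenter in exchange for a known reaction.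

Step 7 (dianion alkylation). The strongly basic organolithium can eliminate or undergo halogen–metal exchange with the easily ionized tetrasubstituted allylic bromide. The fallback sets out from 9 and comes back at 14, replacing the anionic SN2 step by cation chemistry. Alcohol 9 is ionized with BF3·OEt2 in CH2Cl2 at −78 °C in the presence of 2-[(trimethylsilyl)methyl]prop-2-en-1-yl acetate (Hosomi–Sakurai allylation, attack at the primary terminus of the allyl cation). This gives 2-methylidene-4-[(4aR,8aS)-2,5,5,8a-tetramethyl-3,4,4a,5,6,7,8,8a-octahydronaphthalen-1-yl]butyl acetate F2, and K2CO3 in MeOH then gives 14.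

Step 8 (α-hydroxymethylation and lactonization). Under amine catalysis the aldol adduct can dehydrate to the α-methylene aldehyde or racemize, and 17 is a β-acyloxy aldehyde. The fallback sets out from 15 and comes back at 17, and builds the same stereocenter with a formyl cation equivalent instead of formaldehyde.
- Organocatalytic SN1-type α-alkylation of 15 with 1,3-benzodithiolylium tetrafluoroborate gives methyl (3S)-3-(1,3-benzodithiol-2-yl)-4-oxobutanoate F3. Conditions: the antipode of 5-benzyl-2-tert-butyl-3-methylimidazolidin-4-one that gives the (3S) product (20 mol%), benzoic acid, NaH2PO4, MeCN/H2O, 0 °C.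
- NaBH4 in MeOH reduces the aldehyde to methyl (3S)-3-(1,3-benzodithiol-2-yl)-4-hydroxybutanoate F4, which closes on acidification (p-TsOH) to (4S)-4-(1,3-benzodithiol-2-yl)oxolan-2-one F5, a stable carrier of the stereocenter.
- HgO and aq. HBF4 in THF unveil 17 immediately before step 9. In this variant the original aldehyde carbon of 15 becomes the lactone CH2O and the dithioacetal carbon becomes the formyl group.

**Further compounds**
F1 | step 2 | methyl (1R,4aS,8aR)-5,5,8a-trimethyl-2-oxodecahydronaphthalene-1-carboxylate | O=C1[C@H](C(=O)OC)[C@]2(C)CCCC(C)(C)[C@@H]2CC1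
F2 | step 7 | 2-methylidene-4-[(4aR,8aS)-2,5,5,8a-tetramethyl-3,4,4a,5,6,7,8,8a-octahydronaphthalen-1-yl]butyl acetate | CC1=C(CCC(=C)COC(C)=O)[C@@]2(C)CCCC(C)(C)[C@H]2CC1
F3 | step 8 | methyl (3S)-3-(1,3-benzodithiol-2-yl)-4-oxobutanoate | COC(=O)C[C@@H](C=O)C1Sc2ccccc2S1
F4 | step 8 | methyl (3S)-3-(1,3-benzodithiol-2-yl)-4-hydroxybutanoate | COC(=O)C[C@@H](CO)C1Sc2ccccc2S1
F5 | step 8 | (4S)-4-(1,3-benzodithiol-2-yl)oxolan-2-one | S1c2ccccc2SC1[C@@H]1COC(=O)C1
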